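## Retrosynthetic overview
1. The last bond is the C8–O ester. The 8,9-diol of the tricyclic core is acylated with (E)-2-(acetoxymethyl)but-2-enoic acid, made from acetaldehyde and an acrylate by a Morita–Baylis–Hillman reaction and allylic transposition.
2. The ten-membered carbocycle and the α-methylene-γ-lactone come from the C6–C7 bond. A (Z)-enal is allylated intramolecularly (CrCl2) by a 2-(bromomethyl)enoate, and methyl acrylate brings in C11–C13 at a C7 aldehyde.
3. Key step: the furanone ring and quaternary C10 form by gold-triggered 5-endo-dig O-cyclisation of an α-hydroxy-α-alkynyl methyl ketone, with a 1,2-shift of C9 from C1 to C10.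
4. That ketol comes from two successive carbanion additions to the carbonyl of L-erythronolactone acetonide: first the C2–C6 enyne acetylide, then an acetyl anion equivalent. The lactone is the only source of chirality (C8, C9).
5. Ring order: the furanone forms first, then the carbocycle and the lactone in one operation. The dioxolane is only a protecting ring.

Assumption: 2,3-O-isopropylidene-L-erythronolactone is taken as purchasable from carbohydrate building-block suppliers, like its D-antipode.

Atom labels follow germacrane numbering of the target: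
- C1: ketone carbon
- C2=C3: furanone alkene
- C4=C5: Z-alkene, with C15 methyl on C4
- C6: lactone O–CH
- C7: ring-fusion CH
- C8: ester CH
- C9: carbinol CH
- C10: quaternary carbon, with C14 methyl
- C11=C13: exocyclic methylene
- C12: lactone C=O

## Route

Step 1
Reactants: 1 (Z)-3-methylpent-2-en-4-yn-1-ol
Product: 2 (Z)-tert-butyldimethyl[(3-methylpent-2-en-4-yn-1-yl)oxy]silane
Conditions: TBSCl, imidazole, CH2Cl2, 0 → 23 °C
Reagents that add atoms: tert-butyldimethylsilyl chloride, CC(C)(C)[Si](C)(C)Cl
Why: Standard silylation of a primary allylic alcohol masks the C6 oxygen, which would otherwise add to the triple bond (furan formation) once that bond is activated in steps 2 and 4; the Z-alkene (C4=C5 of the target) is untouched.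

Step 2
Reactants: 2 silyl enyne; 3 2,3-O-isopropylidene-L-erythronolactone; 4 ethyl vinyl ether
Product: 9 (3R,6Z)-8-(tert-butyldimethylsilyloxy)-3-hydroxy-3-[(4S,5S)-5-(hydroxymethyl)-2,2-dimethyl-1,3-dioxolan-4-yl]-6-methyloct-6-en-4-yn-2-one, via lithium acetylide 5 (not isolated), via lactol 6 (not isolated), via 1-ethoxyvinyllithium 7 (not isolated), via enol ether diol 8 (not isolated)
Conditions: 2, n-BuLi, THF, −78 °C; 3, −78 °C, 1 h; MgBr2·OEt2, then 7 (from 4, t-BuLi, THF, −78 → 0 °C), −78 → 0 °C; 0.5 M HCl, THF, 0 °C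
Reagents that add atoms: water, O
Why: Two sequential 1,2-additions to a lactone carbonyl: the acetylide stops at the lactolate at −78 °C, warming opens it to the ynone, the acetyl anion equivalent then adds under Cram chelate control (Mg2+ bridging C1=O and O9, attack from the H9 side opposite C8) to set 1R, and dilute acid hydrolyses the enol ether to the methyl ketone.

Step 3
Reactants: 9 ketol diol
Product: 10 (3R,6Z)-8-(tert-butyldimethylsilyloxy)-3-[(4S,5S)-5-(tert-butyldimethylsilyloxymethyl)-2,2-dimethyl-1,3-dioxolan-4-yl]-3-hydroxy-6-methyloct-6-en-4-yn-2-one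
Conditions: TBSCl (1.1 equiv), imidazole, CH2Cl2, 0 °C
Reagents that add atoms: tert-butyldimethylsilyl chloride, CC(C)(C)[Si](C)(C)Cl
Why: Selective silylation of the primary C7 hydroxyl over the tertiary C1 hydroxyl draws any six-membered hemiketal back to the open ketol and removes the only free OH that could attack the alkyne (6-exo-dig) in step 4.

Step 4
Reactants: 10 bis-silyl ketol
Product: 11 (2R)-2-[(4S,5S)-5-(tert-butyldimethylsilyloxymethyl)-2,2-dimethyl-1,3-dioxolan-4-yl]-5-[(2Z)-4-(tert-butyldimethylsilyloxy)but-2-en-2-yl]-2-methylfuran-3(2H)-one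
Conditions: Ph3PAuNTf2 (5 mol %), 4 Å MS, CH2Cl2, 0 → 23 °C
Reagents that add atoms: none
Why: Proposed new method: monovalent gold activates the enyne triple bond and the acetyl oxygen attacks C3 (5-endo-dig; C3 is the carbon whose positive charge the alkenyl group stabilises) to give a flat cyclic oxocarbenium ion carrying a vinyl–gold bond; the C1–C9 σ bond, which stands perpendicular to that ring, then migrates suprafacially to C10 while C1–OH becomes the C1 ketone (α-ketol-type 1,2-shift), and the released proton cleaves the C2–Au bond; C9 lands on the ring face it left, so 1R is converted into 10R with retention at C9, and C9 is the only group on C1 that can migrate; the closest known reaction type is the PtCl2- or AuCl3-catalysed cycloisomerisation of 2-hydroxy-2-alkynyl ketones to 3(2H)-furanones with a 1,2-alkyl shift, shown for simple alkyl groups and ring contractions but not for a stereogenic oxygen-bearing secondary carbon, for centre-to-centre chirality transfer from an acyclic carbinol, or for a conjugated (Z)-enyne carrying an allylic silyl ether.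

Step 5
Reactants: 11 bis-silyl furanone
Product: 12 (2R)-5-[(2Z)-4-hydroxybut-2-en-2-yl]-2-[(4S,5S)-5-(hydroxymethyl)-2,2-dimethyl-1,3-dioxolan-4-yl]-2-methylfuran-3(2H)-one
Conditions: HF·pyridine, pyridine, THF, 0 → 23 °C
Reagents that add atoms: none
Why: Buffered fluoride desilylation removes both primary TBS ethers at once and leaves the acetonide, the furanone and the Z-alkene alone.

Step 6
Reactants: 12 furanone diol
Product: 13 (4R,5S)-2,2-dimethyl-5-{(2R)-2-methyl-3-oxo-5-[(2Z)-4-oxobut-2-en-2-yl]-2,3-dihydrofuran-2-yl}-1,3-dioxolane-4-carbaldehyde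
Conditions: Dess–Martin periodinane (2.5 equiv), CH2Cl2, 0 → 23 °C
Reagents that add atoms: none
Why: Dess–Martin oxidation takes both primary alcohols to aldehydes under near-neutral conditions, so C8 is not epimerised and the (Z)-enal is not isomerised (the descriptor at C8 changes only because the priorities change).

Step 7
Reactants: 13 dialdehyde; 14 methyl acrylate
Product: 15 methyl 2-{hydroxy[(4S,5S)-2,2-dimethyl-5-{(2R)-2-methyl-3-oxo-5-[(2Z)-4-oxobut-2-en-2-yl]-2,3-dihydrofuran-2-yl}-1,3-dioxolan-4-yl]methyl}prop-2-enoate (C7 epimers)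
Conditions: 14 (5 equiv), quinuclidine (0.3 equiv), MeOH (1 equiv), neat, 23 °C
Reagents that add atoms: none
Why: Morita–Baylis–Hillman reaction: the α-alkoxy aliphatic C7 aldehyde is much more electrophilic than the β,β-disubstituted conjugated C6 enal, the fast quinuclidine/MeOH variant limits base contact of C8, and the new C7 carbinol centre is erased in step 8.

Step 8
Reactants: 15 Baylis–Hillman alcohol
Product: 16 methyl (2Z)-2-(bromomethyl)-3-[(4S,5S)-2,2-dimethyl-5-{(2R)-2-methyl-3-oxo-5-[(2Z)-4-oxobut-2-en-2-yl]-2,3-dihydrofuran-2-yl}-1,3-dioxolan-4-yl]prop-2-enoate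
Conditions: NBS, Me2S, CH2Cl2, 0 → 23 °C
Reagents that add atoms: N-bromosuccinimide, O=C1CCC(=O)N1Br
Why: Corey–Kim-type activation of the allylic alcohol followed by SN2′ attack of bromide gives the conjugated (Z)-2-(bromomethyl)enoate under neutral conditions that the acetonide and the enal tolerate.

Step 9
Reactants: 16 bromo enal
Product: 18 (4Z,6R,7S,8S,9S,10R)-8,9-(isopropylidenedioxy)-1-oxo-3,10-epoxygermacra-2,4,11(13)-trien-12,6-olide, via hydroxy ester 17 (not isolated)
Conditions: CrCl2 (8 equiv), THF, 0.002 M, slow addition, 23 °C; work-up; PPTS (cat.), CH2Cl2, 23 °C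
Reagents that add atoms: none
Why: Intramolecular Nozaki–Hiyama allylation with divalent chromium: the allylchromium adds through its γ-carbon C7 to the C6 aldehyde, bond formation anti to the C8–C9 bond with H8 eclipsing the alkene (A(1,3) strain) sets 7S, the short tether through the furanone favours H6 and H7 trans (6R), and the C6 alkoxide closes the lactone while O8 is still locked in the acetonide.

Step 10
Reactants: 18 lactone acetonide
Product: 19 (4Z,6R,7R,8S,9S,10R)-8,9-dihydroxy-1-oxo-3,10-epoxygermacra-2,4,11(13)-trien-12,6-olide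
Conditions: TFA–H2O (9:1), CH2Cl2, 0 °C
Reagents that add atoms: none
Why: Acid hydrolysis of the acetonide at low temperature frees the 8,9-diol, and the acidic medium avoids the base-induced translactonisation from O6 to O8.

Step 11
Reactants: 20 acetaldehyde; 21 tert-butyl acrylate
Product: 22 tert-butyl 3-hydroxy-2-methylidenebutanoate (racemic)
Conditions: quinuclidine (0.25 equiv), MeOH (0.75 equiv), neat, 23 °C
Reagents that add atoms: none
Why: Morita–Baylis–Hillman reaction of a simple aldehyde with an acrylate; the carbinol centre disappears in step 12.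

Step 12
Reactants: 22 Baylis–Hillman ester
Product: 24 tert-butyl (E)-2-(acetoxymethyl)but-2-enoate, via secondary acetate 23 (not isolated)
Conditions: Ac2O, Et3N, DMAP (cat.), THF, 0 → 23 °C; then DABCO (0.2 equiv), reflux
Reagents that add atoms: acetic anhydride, CC(=O)OC(C)=O
Why: Acetylation is followed by a DABCO-catalysed SN2′–SN2′ allylic transposition of the acetate, which ends at the thermodynamic trisubstituted alkene with the methyl group trans to the ester carbonyl (E).

Step 13
Reactants: 24 tert-butyl ester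
Product: 25 (E)-2-(acetoxymethyl)but-2-enoic acid
Conditions: TFA, CH2Cl2, 0 → 23 °C
Reagents that add atoms: none
Why: Acidolysis of the tert-butyl ester (loss of isobutene) leaves the primary allylic acetate and the alkene geometry intact.

Step 14
Reactants: 19 diol lactone; 25 side-chain acid
Product: 27 target CNP0231561.1 [(4Z,6R,7S,8S,9S,10R)-9-hydroxy-1-oxo-3,10-epoxygermacra-2,4,11(13)-trien-12,6-olid-8-yl (E)-2-(acetoxymethyl)but-2-enoate], via mixed anhydride 26 (not isolated)
Conditions: 25 (1.05 equiv), 2,4,6-Cl3C6H2COCl, Et3N, toluene, 23 °C; then 19, DMAP, toluene, 0 °C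
Reagents that add atoms: none
Why: Yamaguchi esterification with one equivalent of acid acylates the C8 hydroxyl, because the C9 hydroxyl is neopentyl-like (next to quaternary C10) and much more hindered; no stereocentre is touched.

## Compound list
1 | (Z)-3-methylpent-2-en-4-yn-1-ol | OC/C=C(/C)C#C | starting material
2 | (Z)-tert-butyldimethyl[(3-methylpent-2-en-4-yn-1-yl)oxy]silane | CC(C)(C)[Si](C)(C)OC/C=C(/C)C#C | intermediate
3 | 2,3-O-isopropylidene-L-erythronolactone, (3aS,6aS)-2,2-dimethyldihydrofuro[3,4-d][1,3]dioxol-4(3aH)-one | O=C1[C@H]2OC(C)(C)O[C@H]2CO1 | starting material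
4 | ethyl vinyl ether | C=COCC | starting material
5 | lithium acetylide of 2 | CC(C)(C)[Si](C)(C)OC/C=C(/C)C#C[Li] | intermediate
6 | lactol, (3aS,6aS)-4-[(3Z)-5-(tert-butyldimethylsilyloxy)-3-methylpent-3-en-1-yn-1-yl]-2,2-dimethyltetrahydrofuro[3,4-d][1,3]dioxol-4-ol (anomers; lithium alkoxide in the flask) | CC(C)(C)[Si](C)(C)OC/C=C(/C)C#CC1(O)[C@H]2OC(C)(C)O[C@H]2CO1 | intermediate
7 | 1-ethoxyvinyllithium | [Li]C(=C)OCC | intermediate
8 | enol ether diol, (3R,6Z)-8-(tert-butyldimethylsilyloxy)-2-ethoxy-3-[(4S,5S)-5-(hydroxymethyl)-2,2-dimethyl-1,3-dioxolan-4-yl]-6-methylocta-1,6-dien-4-yn-3-ol | CC(C)(C)[Si](C)(C)OC/C=C(/C)C#C[C@](O)(C(=C)OCC)[C@H]1OC(C)(C)O[C@H]1CO | intermediate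
9 | ketol diol, (3R,6Z)-8-(tert-butyldimethylsilyloxy)-3-hydroxy-3-[(4S,5S)-5-(hydroxymethyl)-2,2-dimethyl-1,3-dioxolan-4-yl]-6-methyloct-6-en-4-yn-2-one | CC(C)(C)[Si](C)(C)OC/C=C(/C)C#C[C@](O)(C(C)=O)[C@H]1OC(C)(C)O[C@H]1CO | intermediate
10 | bis-silyl ketol (9 with the C7 hydroxyl as TBS ether) | CC(C)(C)[Si](C)(C)OC/C=C(/C)C#C[C@](O)(C(C)=O)[C@H]1OC(C)(C)O[C@H]1CO[Si](C)(C)C(C)(C)C | intermediate
11 | bis-silyl furanone, (2R)-2-[(4S,5S)-5-(TBSOCH2)-2,2-dimethyl-1,3-dioxolan-4-yl]-5-[(2Z)-4-(TBSO)but-2-en-2-yl]-2-methylfuran-3(2H)-one | CC(C)(C)[Si](C)(C)OC/C=C(/C)C1=CC(=O)[C@](C)(O1)[C@H]2OC(C)(C)O[C@H]2CO[Si](C)(C)C(C)(C)C | intermediate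
12 | furanone diol | OC/C=C(/C)C1=CC(=O)[C@](C)(O1)[C@H]2OC(C)(C)O[C@H]2CO | intermediate
13 | dialdehyde, (4R,5S)-dioxolane-4-carbaldehyde carrying the (2R)-furanone and the (Z)-enal | O=C/C=C(/C)C1=CC(=O)[C@](C)(O1)[C@H]2OC(C)(C)O[C@H]2C=O | intermediate
14 | methyl acrylate | C=CC(=O)OC | starting material
15 | Baylis–Hillman alcohol (C7 epimers) | O=C/C=C(/C)C1=CC(=O)[C@](C)(O1)[C@H]2OC(C)(C)O[C@H]2C(O)C(=C)C(=O)OC | intermediate
16 | (Z)-2-(bromomethyl)enoate enal | O=C/C=C(/C)C1=CC(=O)[C@](C)(O1)[C@H]2OC(C)(C)O[C@H]2/C=C(\CBr)C(=O)OC | intermediate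
17 | macrocyclic hydroxy ester, methyl (4Z,6R,7S,8S,9S,10R)-6-hydroxy-8,9-(isopropylidenedioxy)-1-oxo-3,10-epoxygermacra-2,4,11(13)-trien-12-oate | C=C(C(=O)OC)[C@H]1[C@H](O)/C=C(/C)C2=CC(=O)[C@](C)(O2)[C@H]3OC(C)(C)O[C@H]31 | intermediate
18 | lactone acetonide, (4Z,6R,7S,8S,9S,10R) | C=C1C(=O)O[C@@H]2/C=C(/C)C3=CC(=O)[C@](C)(O3)[C@H]4OC(C)(C)O[C@H]4[C@@H]12 | intermediate
19 | diol lactone, (4Z,6R,7R,8S,9S,10R) | C=C1C(=O)O[C@@H]2/C=C(/C)C3=CC(=O)[C@](C)(O3)[C@@H](O)[C@@H](O)[C@@H]12 | intermediate
20 | acetaldehyde | CC=O | starting material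
21 | tert-butyl acrylate | C=CC(=O)OC(C)(C)C | starting material
22 | tert-butyl 3-hydroxy-2-methylidenebutanoate (racemic) | CC(O)C(=C)C(=O)OC(C)(C)C | intermediate
23 | tert-butyl 3-acetoxy-2-methylidenebutanoate (racemic) | CC(OC(C)=O)C(=C)C(=O)OC(C)(C)C | intermediate
24 | tert-butyl (E)-2-(acetoxymethyl)but-2-enoate | CC(C)(C)OC(=O)/C(=C/C)COC(C)=O | intermediate
25 | (E)-2-(acetoxymethyl)but-2-enoic acid | OC(=O)/C(=C/C)COC(C)=O | intermediate
26 | (E)-2-(acetoxymethyl)but-2-enoic 2,4,6-trichlorobenzoic anhydride | O=C(OC(=O)/C(=C/C)COC(C)=O)c1c(Cl)cc(Cl)cc1Cl | intermediate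
27 | CNP0231561.1 | C=C1C(=O)O[C@@H]2/C=C(/C)C3=CC(=O)[C@](C)(O3)[C@@H](O)[C@@H](OC(=O)/C(=C/C)COC(C)=O)[C@@H]12 | target

## Step count and risks
Total steps: 14. Longest linear sequence: 11 (steps 1–10 and 14). The side chain (steps 11–13) runs in parallel.

**Step 2 (one-pot double addition, 1R centre).**
- Risks: the acetyl anion equivalent may add in the Felkin–Anh sense and give mainly 1S, or it may enolise the ynone at C9.
- Fallback: the order of the two C–C bond formations is inverted. It sets out from 3.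
- Reagent 7 is added first (THF, −78 °C) and the 1-ethoxyvinyl lactol F1 is isolated.
- In the open α-ethoxy enone form of this lactol, the metal is held between C=O and OEt rather than O9.
- Acetylide 5 (2.2 equiv, THF, −78 → −20 °C) then adds. The same non-chelate facial bias that gave the wrong epimer in the first order now places the alkynyl and acetyl units the other way round and delivers 1R.
- The fallback comes back to the route at 8, which is hydrolysed to 9 as before.

**Step 4 (proposed new cyclisation/1,2-shift).**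
- Risks: the oxygenated C9 may migrate sluggishly, the dioxolane oxygen O9 or the C6 silyl ether oxygen may attack C3 instead, or the oxocarbenium ion may lose a proton from C14.
- Fallback: known chemistry only, in which the C9–C10 bond is present from the start. It sets out from 3.
- MeLi (1 equiv, THF, −78 °C) gives the methyl lactol F2.
- CH2=CHMgBr (3 equiv, THF, 0 °C) adds to its open keto form under chelate control and gives the tertiary allylic alcohol diol F3, with C10 already in its final configuration.
- TBSCl/imidazole gives the primary silyl ether F4.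
- Ozonolysis (O3, CH2Cl2, −78 °C; Me2S) gives the α-hydroxy aldehyde F5.
- Acetylide 5 (2.2 equiv) adds to give the propargylic diol F6. Its C1 epimers are irrelevant.
- Dess–Martin oxidation gives the α′-hydroxy ynone F7.
- Et2NH (EtOH, 23 °C) adds to the ynone to give the enaminone F8. Aqueous AcOH then closes the tertiary hydroxyl onto C3 with loss of the amine, the classical conversion of an acetylenic ketol into a 3(2H)-furanone.
- The fallback comes back at 11 and costs four more steps.

**Step 9 (ten-membered ring closure, 6R and 7S).**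
- Risks: oligomerisation, a cis ring fusion (closed transition states of 2-alkoxycarbonyl allyl metals often favour syn products), or reductive 1,4-elimination of O8.
- Fallback: the allyl metal is replaced by an isolable allylsilane and an open transition state. It sets out from 13 and replaces steps 7–9.
- Trimethyl phosphonoacetate is alkylated (NaH, ICH2SiMe3) to give the silyl phosphonate F9.
- A Horner–Wadsworth–Emmons reaction (LiCl, DBU, MeCN, 0 °C) at the more electrophilic C7 aldehyde gives the 2-(trimethylsilylmethyl)enoate allylsilane F10.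
- BF3·OEt2 (CH2Cl2, −78 °C, high dilution) triggers an intramolecular Hosomi–Sakurai reaction at the enal to give 17. The sense of ring fusion can be changed by switching to fluoride activation.
- PPTS closes the lactone, and the fallback comes back at 18.

## Further compounds
F1 | step 2 | 1-ethoxyvinyl lactol, (3aS,6aS)-4-(1-ethoxyvinyl)-2,2-dimethyltetrahydrofuro[3,4-d][1,3]dioxol-4-ol (anomers) | C=C(OCC)C1(O)[C@H]2OC(C)(C)O[C@H]2CO1
F2 | step 4 | methyl lactol, (3aS,6aS)-2,2,4-trimethyltetrahydrofuro[3,4-d][1,3]dioxol-4-ol (anomers) | CC1(O)[C@H]2OC(C)(C)O[C@H]2CO1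
F3 | step 4 | tertiary allylic alcohol diol, (2S)-2-[(4S,5S)-5-(hydroxymethyl)-2,2-dimethyl-1,3-dioxolan-4-yl]but-3-en-2-ol | C=C[C@](C)(O)[C@H]1OC(C)(C)O[C@H]1CO
F4 | step 4 | primary silyl ether of F3 | C=C[C@](C)(O)[C@H]1OC(C)(C)O[C@H]1CO[Si](C)(C)C(C)(C)C
F5 | step 4 | α-hydroxy aldehyde, (2R)-2-[(4S,5S)-5-(TBSOCH2)-2,2-dimethyl-1,3-dioxolan-4-yl]-2-hydroxypropanal | O=C[C@](C)(O)[C@H]1OC(C)(C)O[C@H]1CO[Si](C)(C)C(C)(C)C
F6 | step 4 | propargylic diol (C1 epimers, C10 as in F5) | CC(C)(C)[Si](C)(C)OC/C=C(/C)C#CC(O)[C@](C)(O)[C@H]1OC(C)(C)O[C@H]1CO[Si](C)(C)C(C)(C)C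
F7 | step 4 | α′-hydroxy ynone (10R) | CC(C)(C)[Si](C)(C)OC/C=C(/C)C#CC(=O)[C@](C)(O)[C@H]1OC(C)(C)O[C@H]1CO[Si](C)(C)C(C)(C)C
F8 | step 4 | enaminone (diethylamine adduct of F7 at C3) | CC(C)(C)[Si](C)(C)OC/C=C(/C)C(=CC(=O)[C@](C)(O)[C@H]1OC(C)(C)O[C@H]1CO[Si](C)(C)C(C)(C)C)N(CC)CC
F9 | step 9 | silyl phosphonate, methyl 2-(dimethoxyphosphoryl)-3-(trimethylsilyl)propanoate | COC(=O)C(C[Si](C)(C)C)P(=O)(OC)OC
F10 | step 9 | 2-(trimethylsilylmethyl)enoate allylsilane (E/Z mixture at C7=C11) | O=C/C=C(/C)C1=CC(=O)[C@](C)(O1)[C@H]2OC(C)(C)O[C@H]2C=C(C[Si](C)(C)C)C(=O)OC
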